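(The numbers of this flask come from no measurement, and the outcome is calculated.)

The ratio you want to carry here is the free share: free product over all product, counting idle adduct as product. Because the adduct is kept at balance, this share is one over one plus 60 L mol⁻¹ times the dissolved starting material.

| setting | noon | midnight | dusk |
|---|---|---|---|
| solid substrate | 0.0080 M | 0.025 M | 0.080 M |
| time | 25 h | 25 h | 25 h |

- [product] (only what is free in solution) at the end for noon, midnight, dusk, in this order
- how the row runs (rises, then falls / falls all the way / hardly changes / falls, then rises / rises all the way)

- a species is counted by the solid substrate in it: one idle adduct counts as two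
- amounts and yields of product count idle adduct too
- given per volume of solution although it is solid: solid substrate
- at the start none of the solid substrate is in solution
- in an amount of product, one idle adduct counts as one product
- the concentration of product that is asked is that of its free form alone
- "hardly changes" means that all values lie within two and a half points (for a concentration: within two and a half percent of the largest)
- run time (noon): 25 h

Solid substrate dissolves into starting material, which passes down a chain to product and also ties up product as idle adduct. In the dusk flask, solid enters at 0.13 h⁻¹ times the gap below the solubility of 27 mM, while starting material leaves at 0.12 h⁻¹. The level therefore approaches a steady state with a time constant of 4.00 h, at 17.5% of the charge. At that feed the dusk charge would last 47.6 h, longer than the run of 25 h, so the level still holds at the end. My reckoning puts 54.3% as the free share in the dusk flask. The midnight charge, at the same feed, would last 14.8 h, shorter than the run, so its level can fall before the end, and for now I take the free share as one at midnight and at noon. As a rough estimate, I let the noon and midnight charges reach intermediate C in one lot after the mean waits of steps 1 to 3, 18.6 h, so step 4 gives 1.79 × 10⁻⁴ M at noon and 5.60 × 10⁻⁴ M at midnight. In the dusk flask I let intermediate C grow at the steady feed after a wait of 14.3 h, which gives 1.84 × 10⁻⁴ M free. My row therefore rises, then falls.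

The forecast gives 2.200 × 10⁻⁴ M, 4.500 × 10⁻⁴ M and 3.100 × 10⁻⁴ M, a row that rises, then falls, with “free product peaks in the middle run”.

The flasks give 2.17 × 10⁻⁴ M, 4.40 × 10⁻⁴ M and 3.05 × 10⁻⁴ M, a row that rises, then falls.

    starting material → intermediate A (k1 = 0.12 h⁻¹)
    intermediate A → intermediate B (k2 = 0.11 h⁻¹)
    intermediate B → intermediate C (k3 = 0.85 h⁻¹)
    intermediate C → product (k4 = 0.0035 h⁻¹)
    solid substrate ⇌ starting material, rate k5*(cs5 - [starting material]) while solid is left; crystals form when [starting material] > cs5 (cs5 = 27 mM, k5 = 0.13 h⁻¹)
    starting material + product ⇌ idle adduct, settled at all times (K6 = 60 L mol⁻¹)

The dusk reading is 0.381% of the charge. Product at the end of the dusk flask, adduct counted, stands at 0.699% of the charge, and the free share of 54.3% makes that 0.380%. In the midnight flask, starting material ends at 9.45% of the charge, which gives a free share of 87.6%. Its product of 2.01% of the charge, adduct counted, then leaves 1.76% of the charge free, and the midnight reading is 1.76%.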